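**Assumption:** the SMILES is taken literally (ring carbons cis across both the oxirane and the C9=C10 alkene, C2=C3 trans). Ring atoms are numbered C1 (quaternary), C2=C3, C4 (ester carbinol), C5/C6 (oxirane), C7, C8, C9 (bears CH2OH), C10, C11; the side chain is C1′–C5′ with the carbinol at C3′. Ligand antipodes are chosen for the face selectivity required.

## Retrosynthetic overview
1. Target 27 ⇐ macrocyclic C4 alcohol 23 (late ester reduction, senecioylation, desilylation).
2. Eleven-membered carbocycle ⇐ C3–C4 bond by reductive alkyne–aldehyde macrocyclisation of ynal 21 (proposed new chiral-carbene nickel method; sets C4).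
3. 21 ⇐ E-selective Wittig union at C9=C10 of aldehyde 9 (fragment A) and ylide 18 (fragment B).
4. Fragment A ⇐ geraniol: copper-catalysed SN2′ alkynylation sets quaternary C1; Shi epoxidation then isomerisation sets C3′.
5. Fragment B ⇐ 3-silyloxypropanal: Still–Gennari Z-olefination, Sharpless epoxidation sets C5/C6. Ring order: oxirane first (step 10), carbocycle second (step 18).

## Route

### Fragment A

**Step 1**
Reactants: 1 geraniol
Product: 2 geranyl diethyl phosphate
Conditions: ClP(O)(OEt)2, Et3N, DMAP (cat.), CH2Cl2, 0 °C to rt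
Reagents that add atoms: diethyl chlorophosphate CCOP(=O)(Cl)OCC
Why: Standard phosphorylation of a primary allylic alcohol gives the leaving group for copper-catalysed allylic substitution; no stereocentre is formed and the E alkene is untouched.

**Step 2**
Reactants: 2 geranyl diethyl phosphate
Product: 3 [(3S)-3-ethenyl-3,7-dimethyloct-6-en-1-yn-1-yl]trimethylsilane
Conditions: (i-Bu)2AlC≡CSiMe3 (1.5 equiv, preformed from i-Bu2AlH and Me3SiC≡CH), CuCl2·2H2O (5 mol%), trans-1-(2,6-diisopropylphenyl)-4,5-diphenyl-3-(2-sulfonatophenyl)-4,5-dihydroimidazolium inner salt (5.5 mol%), THF, −15 °C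
Reagents that add atoms: diisobutyl[(trimethylsilyl)ethynyl]aluminium CC(C)C[Al](CC(C)C)C#C[Si](C)(C)C
Why: Carbene–copper-catalysed enantioselective SN2′ allylic substitution with an alkynylaluminium (the divalent copper salt is reduced in situ to the active monovalent copper–carbene) puts the alkynyl group on the trisubstituted carbon, the ligand antipode being the one that directs attack to the Si face of C3 so that quaternary C1 is S and the vinyl group that becomes C11–C10 is released.

**Step 3**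
Reactants: 3 [(3S)-3-ethenyl-3,7-dimethyloct-6-en-1-yn-1-yl]trimethylsilane
Product: 5 (3S)-3,7-dimethyl-3-[(trimethylsilyl)ethynyl]oct-6-en-1-ol, via B-alkyl-9-BBN adduct 4 (not isolated)
Conditions: 9-BBN, THF, 0 °C to rt; then NaBO3·4H2O, H2O, rt
Reagents that add atoms: 9-borabicyclo[3.3.1]nonane B1C2CCCC1CCC2; sodium perborate [Na+].[Na+].O[B-]1(O)OO[B-](O)(O)OO1
Why: Hydroboration–oxidation: 9-BBN adds anti-Markovnikov to the monosubstituted vinyl group far faster than to the trisubstituted alkene or the doubly hindered silylalkyne, and mild perborate oxidation gives the primary alcohol without C–Si cleavage.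

**Step 4**
Reactants: 5 (3S)-3,7-dimethyl-3-[(trimethylsilyl)ethynyl]oct-6-en-1-ol
Product: 6 (3S)-5-[(2S)-3,3-dimethyloxiran-2-yl]-3-methyl-3-[(trimethylsilyl)ethynyl]pentan-1-ol
Conditions: 1,2:4,5-di-O-isopropylidene-β-L-erythro-2,3-hexodiulo-2,6-pyranose (L-fructose-derived Shi ketone, 30 mol%), KHSO5 (as 2KHSO5·KHSO4·K2SO4), K2CO3, Bu4NHSO4, Na2B4O7 buffer, MeCN–CH2(OMe)2–H2O, 0 °C
Reagents that add atoms: potassium peroxymonosulfate [K+].[O-]S(=O)(=O)OO
Why: Shi asymmetric epoxidation: the chiral dioxirane attacks only the electron-rich trisubstituted alkene through the spiro transition state, and the L-fructose-derived ketone gives the S epoxide carbon (the D-fructose ketone gives R), independent of remote C1.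

**Step 5**
Reactants: 6 (3S)-5-[(2S)-3,3-dimethyloxiran-2-yl]-3-methyl-3-[(trimethylsilyl)ethynyl]pentan-1-ol
Product: 7 (3S,6S)-3,7-dimethyl-3-[(trimethylsilyl)ethynyl]oct-7-ene-1,6-diol
Conditions: Al(Oi-Pr)3, toluene, 110 °C
Reagents that add atoms: none
Why: Aluminium alkoxide-mediated epoxide-to-allylic-alcohol isomerisation breaks the tertiary C–O bond with loss of a methyl proton, so the secondary C–O bond keeps its S configuration and the isopropenyl carbinol of the side chain is formed.

**Step 6**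
Reactants: 7 (3S,6S)-3,7-dimethyl-3-[(trimethylsilyl)ethynyl]oct-7-ene-1,6-diol
Product: 8 (3S,6S)-6-hydroxy-3,7-dimethyl-3-[(trimethylsilyl)ethynyl]oct-7-enal
Conditions: TEMPO (10 mol%), PhI(OAc)2, CH2Cl2, rt
Reagents that add atoms: none
Why: The oxoammonium (TEMPO/PhI(OAc)2) oxidation takes the unhindered primary alcohol to the aldehyde much faster than the secondary allylic alcohol and does not over-oxidise.

**Step 7**
Reactants: 8 (3S,6S)-6-hydroxy-3,7-dimethyl-3-[(trimethylsilyl)ethynyl]oct-7-enal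
Product: 9 (3S,6S)-6-[(tert-butyldimethylsilyl)oxy]-3,7-dimethyl-3-[(trimethylsilyl)ethynyl]oct-7-enal (fragment A)
Conditions: TBSCl, imidazole, DMF, rt
Reagents that add atoms: tert-butyldimethylsilyl chloride CC(C)(C)[Si](C)(C)Cl
Why: Imidazole-promoted silylation protects the C3′ hydroxyl so that only C4–OH is free for the later oxidation and acylation; no stereocentre is touched.

### Fragment B

**Step 8**
Reactants: 10 3-[(tert-butyldimethylsilyl)oxy]propanal
Product: 11 methyl (2Z)-5-[(tert-butyldimethylsilyl)oxy]-2-methylpent-2-enoate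
Conditions: (CF3CH2O)2P(O)CH(CH3)CO2Me, KN(SiMe3)2, 18-crown-6, THF, −78 °C
Reagents that add atoms: methyl 2-[bis(2,2,2-trifluoroethoxy)phosphoryl]propanoate COC(=O)C(C)P(=O)(OCC(F)(F)F)OCC(F)(F)F
Why: Still–Gennari olefination: the electron-poor phosphonate with a dissociated potassium counter-ion eliminates from the kinetic adduct and gives the Z trisubstituted enoate (ester cis to C7), the geometry that becomes the cis oxirane.

**Step 9**
Reactants: 11 methyl (2Z)-5-[(tert-butyldimethylsilyl)oxy]-2-methylpent-2-enoate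
Product: 12 (2Z)-5-[(tert-butyldimethylsilyl)oxy]-2-methylpent-2-en-1-ol
Conditions: i-Bu2AlH, CH2Cl2, −78 °C
Reagents that add atoms: none
Why: Aluminium hydride 1,2-reduction of the enoate gives the allylic alcohol with the Z geometry retained.

**Step 10**
Reactants: 12 (2Z)-5-[(tert-butyldimethylsilyl)oxy]-2-methylpent-2-en-1-ol
Product: 13 [(2R,3S)-3-{2-[(tert-butyldimethylsilyl)oxy]ethyl}-2-methyloxiran-2-yl]methanol
Conditions: Ti(Oi-Pr)4 (10 mol%), D-(−)-diethyl tartrate (12 mol%), t-BuOOH, 4 Å sieves, CH2Cl2, −20 °C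
Reagents that add atoms: tert-butyl hydroperoxide CC(C)(C)OO
Why: Sharpless asymmetric epoxidation: the titanium–tartrate complex delivers oxygen to one face of the allylic alcohol, and D-(−)-tartrate on this Z alcohol gives the (2R,3S) epoxy alcohol, which is C5 and C6 of the target with C4 and C7 cis.

**Step 11**
Reactants: 13 [(2R,3S)-3-{2-[(tert-butyldimethylsilyl)oxy]ethyl}-2-methyloxiran-2-yl]methanol
Product: 14 [(2R,3S)-3-{2-[(tert-butyldimethylsilyl)oxy]ethyl}-2-methyloxiran-2-yl]methyl acetate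
Conditions: Ac2O, pyridine, DMAP (cat.), CH2Cl2, 0 °C
Reagents that add atoms: acetic anhydride CC(=O)OC(C)=O
Why: DMAP-catalysed acetylation masks the C4 hydroxyl with a group that later comes off together with the alkynyl silane.

**Step 12**
Reactants: 14 [(2R,3S)-3-{2-[(tert-butyldimethylsilyl)oxy]ethyl}-2-methyloxiran-2-yl]methyl acetate
Product: 15 [(2R,3S)-3-(2-hydroxyethyl)-2-methyloxiran-2-yl]methyl acetate
Conditions: Bu4NF, AcOH, THF, 0 °C to rt
Reagents that add atoms: none
Why: Buffered fluoride desilylation frees the C8 hydroxyl without acid (which could trigger 5-endo opening of the oxirane) and without cleaving the acetate.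

**Step 13**
Reactants: 15 [(2R,3S)-3-(2-hydroxyethyl)-2-methyloxiran-2-yl]methyl acetate
Product: 16 [(2R,3S)-3-(2-iodoethyl)-2-methyloxiran-2-yl]methyl acetate
Conditions: I2, PPh3, imidazole, CH2Cl2, 0 °C
Reagents that add atoms: iodine II
Why: Appel-type iodination (Garegg–Samuelsson conditions) displaces the primary alkoxyphosphonium by iodide, imidazole scavenging the acid so the oxirane survives.

**Step 14**
Reactants: 16 [(2R,3S)-3-(2-iodoethyl)-2-methyloxiran-2-yl]methyl acetate
Product: 18 methyl 4-[(2S,3R)-3-(acetoxymethyl)-3-methyloxiran-2-yl]-2-(triphenylphosphoranylidene)butanoate (fragment B), via phosphonium iodide 17 (not isolated)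
Conditions: Ph3P=CHCO2Me (2.2 equiv), MeCN, 80 °C
Reagents that add atoms: methyl (triphenylphosphoranylidene)acetate COC(=O)C=P(c1ccccc1)(c1ccccc1)c1ccccc1
Why: C-alkylation of the stabilised ylide by the primary iodide followed by transylidation with the second equivalent of ylide gives the α-substituted stabilised ylide under neutral conditions that spare acetate and oxirane.

### Union and endgame

**Step 15**
Reactants: 9 fragment A aldehyde; 18 fragment B ylide
Product: 19 methyl (2E,5S,8S)-2-{2-[(2S,3R)-3-(acetoxymethyl)-3-methyloxiran-2-yl]ethyl}-8-[(tert-butyldimethylsilyl)oxy]-5,9-dimethyl-5-[(trimethylsilyl)ethynyl]deca-2,9-dienoate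
Conditions: toluene, 90 °C
Reagents that add atoms: none
Why: Wittig olefination with an α-branched stabilised ylide is E-selective (ester trans to C11), which places C8 and C11 cis on C9=C10 as in the target; no stereocentre is affected.

**Step 16**
Reactants: 19 Wittig product
Product: 20 methyl (2E,5S,8S)-8-[(tert-butyldimethylsilyl)oxy]-5-ethynyl-2-{2-[(2S,3R)-3-(hydroxymethyl)-3-methyloxiran-2-yl]ethyl}-5,9-dimethyldeca-2,9-dienoate
Conditions: K2CO3, MeOH, rt
Reagents that add atoms: none
Why: Carbonate-catalysed methanolysis removes the acetate and the alkynyl C–SiMe3 group in one operation while the methyl ester, the oxirane and the secondary silyl ether are unchanged.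

**Step 17**
Reactants: 20 alkynol
Product: 21 methyl (2E,5S,8S)-8-[(tert-butyldimethylsilyl)oxy]-5-ethynyl-2-{2-[(2S,3S)-3-formyl-3-methyloxiran-2-yl]ethyl}-5,9-dimethyldeca-2,9-dienoate
Conditions: Dess–Martin periodinane, NaHCO3, CH2Cl2, 0 °C to rt
Reagents that add atoms: none
Why: Buffered Dess–Martin oxidation gives the α,β-epoxy aldehyde, which cannot epimerise because its α-carbon (C5) is fully substituted.

**Step 18**
Reactants: 21 ynal
Product: 23 eleven-membered epoxy alcohol (1S,2E,4R,5R,6S,9E,3′S; 9-CO2Me; 3′-OTBS), via triethylsilyl ether 22 (not isolated)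
Conditions: Ni(cod)2 (20 mol%), (4R,5R)-1,3-bis(2-cyclohexyl-6-methylphenyl)-4,5-diphenyl-4,5-dihydroimidazolium tetrafluoroborate (20 mol%), KOt-Bu (20 mol%), Et3SiH (5 equiv), THF, 21 added over 12 h (final 0.003 M), rt; then PPTS, MeOH, 0 °C
Reagents that add atoms: triethylsilane CC[SiH](CC)CC (silicon held only in 22)
Why: Proposed new method: a zerovalent nickel catalyst bearing a bulky C2-symmetric chiral N-heterocyclic carbene should join the terminal alkyne and the epoxy aldehyde by oxidative cyclisation to an oxanickelacycle, with the new C3–C4 bond at the unhindered alkyne terminus because quaternary C1 blocks the internal carbon, after which σ-bond metathesis with the silane and C–H reductive elimination give the E-allylic silyl ether 22 in the eleven-membered ring, the ligand antipode being chosen to steer bond formation to the Re face of the aldehyde so that C4 is R; the closest known reaction type is the nickel-catalysed reductive alkyne–aldehyde macrocyclisation with achiral carbene ligands and its intermolecular chiral-carbene variant, neither shown for an α,β-epoxy aldehyde, an eleven-membered carbocycle or ligand-controlled stereochemistry in a ring closure.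

**Step 19**
Reactants: 23 macrocyclic ester alcohol
Product: 24 macrocyclic diol (C4–OH and C9–CH2OH; 3′-OTBS; 1S,4R,5R,6S,3′S)
Conditions: i-Bu2AlH, CH2Cl2, −78 °C
Reagents that add atoms: none
Why: Aluminium hydride 1,2-reduction of the methyl enoate to the allylic alcohol is much faster at −78 °C than opening of the hindered trisubstituted oxirane; the alkene geometry is retained.

**Step 20**
Reactants: 24 macrocyclic diol
Product: 25 C9-CH2OTBS mono-silyl ether of 24 (C4–OH free)
Conditions: TBSCl (1.1 equiv), imidazole, CH2Cl2, 0 °C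
Reagents that add atoms: tert-butyldimethylsilyl chloride CC(C)(C)[Si](C)(C)Cl
Why: Silylation is selective for the unhindered primary allylic hydroxyl over the secondary C4 hydroxyl flanked by the fully substituted oxirane carbon.

**Step 21**
Reactants: 25 mono-silyl ether
Product: 26 C4 3-methylbut-2-enoate of 25 (bis-silyl ether; 1S,4R,5S,6S,3′S)
Conditions: 3-methylbut-2-enoyl chloride, pyridine, DMAP, CH2Cl2, 0 °C to rt
Reagents that add atoms: 3-methylbut-2-enoyl chloride CC(C)=CC(=O)Cl
Why: DMAP-catalysed acylation of the C4 alcohol proceeds with retention at C4, and pyridine in place of a stronger amine avoids deconjugation of the senecioyl unit through the vinylketene.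

**Step 22**
Reactants: 26 bis-silyl ether senecioate
Product: 27 target CNP0309478.6
Conditions: HF·pyridine, pyridine, THF, 0 °C to rt
Reagents that add atoms: none
Why: Pyridine-buffered fluoride desilylation removes the primary and the secondary silyl ether without opening the oxirane or cleaving the ester.

## Compound list
1 | geraniol, (2E)-3,7-dimethylocta-2,6-dien-1-ol | CC(C)=CCC/C(C)=C/CO | starting material
2 | geranyl diethyl phosphate | CC(C)=CCC/C(C)=C/COP(=O)(OCC)OCC | intermediate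
3 | [(3S)-3-ethenyl-3,7-dimethyloct-6-en-1-yn-1-yl]trimethylsilane | CC(C)=CCC[C@](C=C)(C)C#C[Si](C)(C)C | intermediate
4 | B-alkyl-9-BBN adduct of 3 (boron on the former vinyl terminus) | CC(C)=CCC[C@](CCB1C2CCCC1CCC2)(C)C#C[Si](C)(C)C | intermediate
5 | (3S)-3,7-dimethyl-3-[(trimethylsilyl)ethynyl]oct-6-en-1-ol | CC(C)=CCC[C@](CCO)(C)C#C[Si](C)(C)C | intermediate
6 | (3S)-5-[(2S)-3,3-dimethyloxiran-2-yl]-3-methyl-3-[(trimethylsilyl)ethynyl]pentan-1-ol | CC1(C)O[C@H]1CC[C@](CCO)(C)C#C[Si](C)(C)C | intermediate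
7 | (3S,6S)-3,7-dimethyl-3-[(trimethylsilyl)ethynyl]oct-7-ene-1,6-diol | C=C(C)[C@@H](O)CC[C@](CCO)(C)C#C[Si](C)(C)C | intermediate
8 | (3S,6S)-6-hydroxy-3,7-dimethyl-3-[(trimethylsilyl)ethynyl]oct-7-enal | C=C(C)[C@@H](O)CC[C@](CC=O)(C)C#C[Si](C)(C)C | intermediate
9 | (3S,6S)-6-[(tert-butyldimethylsilyl)oxy]-3,7-dimethyl-3-[(trimethylsilyl)ethynyl]oct-7-enal (fragment A) | C=C(C)[C@@H](O[Si](C)(C)C(C)(C)C)CC[C@](CC=O)(C)C#C[Si](C)(C)C | intermediate
10 | 3-[(tert-butyldimethylsilyl)oxy]propanal | CC(C)(C)[Si](C)(C)OCCC=O | starting material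
11 | methyl (2Z)-5-[(tert-butyldimethylsilyl)oxy]-2-methylpent-2-enoate | COC(=O)/C(C)=C\CCO[Si](C)(C)C(C)(C)C | intermediate
12 | (2Z)-5-[(tert-butyldimethylsilyl)oxy]-2-methylpent-2-en-1-ol | OC/C(C)=C\CCO[Si](C)(C)C(C)(C)C | intermediate
13 | [(2R,3S)-3-{2-[(tert-butyldimethylsilyl)oxy]ethyl}-2-methyloxiran-2-yl]methanol | OC[C@@]1(C)O[C@H]1CCO[Si](C)(C)C(C)(C)C | intermediate
14 | [(2R,3S)-3-{2-[(tert-butyldimethylsilyl)oxy]ethyl}-2-methyloxiran-2-yl]methyl acetate | CC(=O)OC[C@@]1(C)O[C@H]1CCO[Si](C)(C)C(C)(C)C | intermediate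
15 | [(2R,3S)-3-(2-hydroxyethyl)-2-methyloxiran-2-yl]methyl acetate | CC(=O)OC[C@@]1(C)O[C@H]1CCO | intermediate
16 | [(2R,3S)-3-(2-iodoethyl)-2-methyloxiran-2-yl]methyl acetate | CC(=O)OC[C@@]1(C)O[C@H]1CCI | intermediate
17 | {4-[(2S,3R)-3-(acetoxymethyl)-3-methyloxiran-2-yl]-1-methoxy-1-oxobutan-2-yl}triphenylphosphonium iodide | COC(=O)C(CC[C@@H]1O[C@]1(C)COC(C)=O)[P+](c1ccccc1)(c1ccccc1)c1ccccc1.[I-] | intermediate
18 | methyl 4-[(2S,3R)-3-(acetoxymethyl)-3-methyloxiran-2-yl]-2-(triphenylphosphoranylidene)butanoate (fragment B) | COC(=O)C(CC[C@@H]1O[C@]1(C)COC(C)=O)=P(c1ccccc1)(c1ccccc1)c1ccccc1 | intermediate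
19 | methyl (2E,5S,8S)-2-{2-[(2S,3R)-3-(acetoxymethyl)-3-methyloxiran-2-yl]ethyl}-8-[(tert-butyldimethylsilyl)oxy]-5,9-dimethyl-5-[(trimethylsilyl)ethynyl]deca-2,9-dienoate | C=C(C)[C@@H](O[Si](C)(C)C(C)(C)C)CC[C@](C/C=C(C(=O)OC)\CC[C@@H]1O[C@]1(C)COC(C)=O)(C)C#C[Si](C)(C)C | intermediate
20 | methyl (2E,5S,8S)-8-[(tert-butyldimethylsilyl)oxy]-5-ethynyl-2-{2-[(2S,3R)-3-(hydroxymethyl)-3-methyloxiran-2-yl]ethyl}-5,9-dimethyldeca-2,9-dienoate | C=C(C)[C@@H](O[Si](C)(C)C(C)(C)C)CC[C@](C/C=C(C(=O)OC)\CC[C@@H]1O[C@]1(C)CO)(C)C#C | intermediate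
21 | methyl (2E,5S,8S)-8-[(tert-butyldimethylsilyl)oxy]-5-ethynyl-2-{2-[(2S,3S)-3-formyl-3-methyloxiran-2-yl]ethyl}-5,9-dimethyldeca-2,9-dienoate | C=C(C)[C@@H](O[Si](C)(C)C(C)(C)C)CC[C@](C/C=C(C(=O)OC)\CC[C@@H]1O[C@]1(C)C=O)(C)C#C | intermediate
22 | C4 triethylsilyl ether of 23 (1S,4R,5S,6S,3′S; 2E,9E) | C=C(C)[C@@H](O[Si](C)(C)C(C)(C)C)CC[C@]1(C)/C=C/[C@@H](O[Si](CC)(CC)CC)[C@@]2(C)O[C@H]2CC/C(C(=O)OC)=C\C1 | intermediate
23 | eleven-membered epoxy alcohol: C4–OH, 5,6-epoxide, 9-CO2Me, 3′-OTBS (1S,4R,5R,6S,3′S; 2E,9E; C5 is R by CIP only because C4–OH is free, same spatial arrangement as in 27) | C=C(C)[C@@H](O[Si](C)(C)C(C)(C)C)CC[C@]1(C)/C=C/[C@@H](O)[C@@]2(C)O[C@H]2CC/C(C(=O)OC)=C\C1 | intermediate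
24 | macrocyclic diol: C4–OH, C9–CH2OH, 3′-OTBS (1S,4R,5R,6S,3′S) | C=C(C)[C@@H](O[Si](C)(C)C(C)(C)C)CC[C@]1(C)/C=C/[C@@H](O)[C@@]2(C)O[C@H]2CC/C(CO)=C\C1 | intermediate
25 | C9-CH2OTBS mono-silyl ether of 24 (C4–OH free) | C=C(C)[C@@H](O[Si](C)(C)C(C)(C)C)CC[C@]1(C)/C=C/[C@@H](O)[C@@]2(C)O[C@H]2CC/C(CO[Si](C)(C)C(C)(C)C)=C\C1 | intermediate
26 | C4 3-methylbut-2-enoate, bis-silyl ether (1S,4R,5S,6S,3′S) | C=C(C)[C@@H](O[Si](C)(C)C(C)(C)C)CC[C@]1(C)/C=C/[C@@H](OC(=O)C=C(C)C)[C@@]2(C)O[C@H]2CC/C(CO[Si](C)(C)C(C)(C)C)=C\C1 | intermediate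
27 | CNP0309478.6 (1S,4R,5S,6S,3′S; 2E; 9E with ring carbons cis) | C=C(C)[C@@H](O)CC[C@]1(C)/C=C/[C@@H](OC(=O)C=C(C)C)[C@@]2(C)O[C@H]2CC/C(CO)=C\C1 | target

## Summary
Total step count: 22.
Longest linear sequence: 15 steps (steps 1–7 then 15–22; equally steps 8–14 then 15–22).

## Three steps most likely to fail

**Step 18 (the proposed new step; ring closure and C4).** The fallback sets out from ynal 21 and comes back at alcohol 23 using the known Oppolzer macrocyclisation. Hydroboration of the terminal alkyne of 21 with (c-C6H11)2BH in hexane at 0 °C gives the (E)-alkenyldicyclohexylborane F1. F1 is added slowly to Et2Zn and 5 mol% (+)-DAIB [(2R)-3-exo-(dimethylamino)isoborneol] at high dilution. Boron-to-zinc exchange gives the alkenyl(ethyl)zinc F2, and its amino-alkoxide-catalysed intramolecular addition to the Re face of the aldehyde gives 23 directly as the free alcohol.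

**Step 2 (quaternary C1; the silylalkynyl-aluminium may be sluggish or give SN2 product).** The fallback sets out from geraniol 1 and comes back at enyne 3 by a chirality-transfer sequence.
- Sharpless epoxidation of 1 (Ti(Oi-Pr)4, D-(−)-diethyl tartrate, t-BuOOH) gives (2R,3R)-2,3-epoxygeraniol F3.
- TBSCl and imidazole give its silyl ether F4.
- Yamamoto rearrangement with MeAl(OAr)2 (Ar = 4-bromo-2,6-di-tert-butylphenyl; CH2Cl2, −78 °C) shifts the siloxymethyl group to C3 anti to the breaking C–O bond and gives the α-quaternary (R)-aldehyde F5 with full chirality transfer.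
- Ph3P=CH2 gives the vinyl silyl ether F6, and Bu4NF gives the alcohol F7.
- Dess–Martin oxidation gives the aldehyde F8.
- Dimethyl (1-diazo-2-oxopropyl)phosphonate with K2CO3 in MeOH gives the terminal enyne F9.
- n-BuLi then Me3SiCl gives 3.

**Step 14 (C-alkylation of a stabilised ylide by an unactivated primary iodide).** The fallback sets out from iodide 16 and comes back at 19, skipping 17 and 18. The sodium salt of trimethyl phosphonoacetate (NaH, DMF) is alkylated with 16 to give the phosphonate F10. A Horner–Wadsworth–Emmons reaction of F10 with aldehyde 9 (NaH, THF, 0 °C) gives 19, the minor Z isomer being removed by chromatography.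

## Further compounds
F1 | step 18 | (E)-alkenyldicyclohexylborane from hydroboration of the alkyne of 21 | C=C(C)[C@@H](O[Si](C)(C)C(C)(C)C)CC[C@](C/C=C(C(=O)OC)\CC[C@@H]1O[C@]1(C)C=O)(C)/C=C/B(C1CCCCC1)C1CCCCC1
F2 | step 18 | (E)-alkenyl(ethyl)zinc from boron-to-zinc exchange of F1 | C=C(C)[C@@H](O[Si](C)(C)C(C)(C)C)CC[C@](C/C=C(C(=O)OC)\CC[C@@H]1O[C@]1(C)C=O)(C)/C=C/[Zn]CC
F3 | step 2 | (2R,3R)-2,3-epoxygeraniol | OC[C@H]1O[C@]1(C)CCC=C(C)C
F4 | step 2 | tert-butyldimethylsilyl ether of (2R,3R)-2,3-epoxygeraniol | CC(C)(C)[Si](C)(C)OC[C@H]1O[C@]1(C)CCC=C(C)C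
F5 | step 2 | (2R)-2-{[(tert-butyldimethylsilyl)oxy]methyl}-2,6-dimethylhept-5-enal | CC(C)(C)[Si](C)(C)OC[C@@](C=O)(C)CCC=C(C)C
F6 | step 2 | tert-butyl{[(2S)-2-ethenyl-2,6-dimethylhept-5-en-1-yl]oxy}dimethylsilane | CC(C)(C)[Si](C)(C)OC[C@@](C=C)(C)CCC=C(C)C
F7 | step 2 | (2S)-2-ethenyl-2,6-dimethylhept-5-en-1-ol | OC[C@@](C=C)(C)CCC=C(C)C
F8 | step 2 | (2S)-2-ethenyl-2,6-dimethylhept-5-enal | O=C[C@@](C=C)(C)CCC=C(C)C
F9 | step 2 | (3S)-3-ethenyl-3,7-dimethyloct-6-en-1-yne | C#C[C@@](C=C)(C)CCC=C(C)C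
F10 | step 14 | methyl 4-[(2S,3R)-3-(acetoxymethyl)-3-methyloxiran-2-yl]-2-(dimethoxyphosphoryl)butanoate | COC(=O)C(CC[C@@H]1O[C@]1(C)COC(C)=O)P(=O)(OC)OC
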